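## The problem

Wailupemycin F (22) is an (S)-3,8-dihydroxy-1-tetralone. Tetralone numbering is used for every ring atom below, also in open-chain precursors: C1 ketone, C2 methylene, C3 carbinol, C4 benzylic methylene, C4a/C8a ring fusion, C5 bearing a 4-hydroxy-2-oxo-2H-pyran-6-yl group, C6 phenyl, C7 hydrogen, C8 phenol.

The benzene ring is pentasubstituted and its three carbon substituents (C4a, C5, C6) are contiguous, so the C5–pyranone bond is a hindered biaryl-type bond between the phenyl group and the ring methylene. C3 is the only stereocentre; no second centre can control it, so its configuration must come from a catalyst, an enzyme or a purchased building block. The C3 hydroxyl is β to the C1 ketone and the carbocycle is one dehydration away from a naphthalene-1,8-diol, so once this aldol unit exists, base, strong acid and heat are excluded. The 4-hydroxy-2-pyranone is a vinylogous acid, nucleophilic at its own C3 and open to hydride, alkoxide and electrophilic halogen; it has to travel as an ether and enter after every hydride reduction and bromination.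

The feature that opens the route is that C1 is a salicyl carbonyl (on C8a, next to the C8 hydroxyl) while C3, two atoms away, carries one hydrogen and one oxygen. If C1 is an aldehyde and C2=C3 an enol ester, addition of the formyl C–H across the alkene closes the ring, makes the ketone at its final oxidation level and sets C3 in one isomerisation. The O8–H···O=C1 hydrogen bond turns the formyl C–H toward the chain on C4a.

## Retrosynthesis

**22 ⇐ 21 ⇐ 20 (O–benzyl and O–acetyl).** The last two bonds cut are oxygen–protecting-group bonds: the benzyl ether on the pyranone oxygen of 21 and the acetyl ester on O3 of 20. Benzyl is preferred to methyl or silyl because it leaves by neutral hydrogenolysis. The acetate is the oxygen substituent that the ring-forming step itself delivers, not an added protecting group. It is removed before the benzyl group so that the final operation is a filtration. Both forward steps must be free of base, since E1cB loss of the C3 oxygen would aromatise the ring; an enzyme is therefore asked to cleave the ester.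

**20 ⇐ 19 (C1–C2, with the C3 hydrogen returned to C1).** This cut opens 20 to its isomer, salicylaldehyde 19, which carries a 2-acetoxyallyl group on C4a.
- Against the neighbouring cuts: C2–C3 (aldol of a C1 methyl ketone onto a C3 aldehyde) gives the same aldol but has no dependable handle for enantiocontrol and runs through an arylacetaldehyde. C1–C8a (arene acylation) needs a preformed chiral chain and Lewis acid beside the phenol. C4–C4a leaves C1–C8a still to be made.
- Simplification: 19 is achiral and monocyclic, and all crowded aryl bonds are already in place.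
- Demands on the forward reaction: acyl delivery to the alkene terminus (six-ring, not five-ring), one alkene face, and no decarbonylation, double-bond migration or loss of acetic acid.
- Role of the phenol: the C8 hydroxyl is left free on purpose, because its hydrogen bond keeps the C1–H bond on the side of the tether. A phenoxide-bound rhodium, the mode that assists intermolecular reactions of salicylaldehydes, would sit on the side of C1 remote from the alkene, so no base is used.

**19 ⇐ 18 (C3–O).** Cutting the enol ester C–O bond gives terminal alkyne 18 and acetic acid. O-Acetylation of the corresponding methyl ketone would enolise toward the benzylic carbon C4 and give the conjugated isomer; the alkyne fixes the double bond between C2 and C3. The forward addition must be Markovnikov and must not isomerise the propargyl arene.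

**18 ⇐ 17 ⇐ 11 + 15 (C5–pyranone bond, through boronate 16).** Removing the silyl cap gives 17, and cutting the C5–pyranone bond gives aryl bromide 11 and chloropyranone 15, joined through boronate 16. The pyranone is attached intact and late because it would not survive the hydride reduction and the brominations that precede it. Building it on the ring from a C5 acyl group would cost several steps in the presence of the aldehyde. The coupling must succeed at a carbon flanked by phenyl and the propargyl chain.

**15 ⇐ 14 ⇐ 13 ⇐ 12.** Ether 15 comes from hydroxypyranone 14, the hydrolysis–decarboxylation product of acid chloride 13, which is the self-condensation product of two molecules of malonyl dichloride 12. The whole heterocycle is thus traced to a commodity C3 acid chloride.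

**11 ⇐ 10 ⇐ 9 ⇐ 7 + 8 (oxidation level of C1; C4–C3).** The aldehyde of 11 is traced to benzylic alcohol 10 and methyl ester 9, and the C4–C3 bond is cut to benzylic bromide 7 and trimethylsilylacetylene 8. C1 stays an ester until the alkyne is in place because an aldehyde would not survive radical bromination. The reduction is placed before the pyranone arrives and is also asked to cleave the phenol acetate, so no separate deprotection is needed.

**7 ⇐ 6 ⇐ 5 ⇐ 4 ⇐ 2 + 3; 2 ⇐ 1.** The benzylic C–Br bond leads to 6, the O-acetyl and aryl C–Br bonds to 5 and 4, the C6–phenyl bond to triflate 2 and phenylboronic acid 3, and the O–S bond to methyl orsellinate 1. Orsellinate already holds C1 (ester), the C8 hydroxyl and C4 (methyl) in the right positions. Its two hydroxyls are differentiated by the hydrogen bond to the ester. The forward steps need bromination para to the remaining hydroxyl (C5 is the only para position) and a phenol mask for the radical step.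

## Roads not taken

**Alternative 1:** The cut runs through C4a–C8a and C5–C6, so both carbocycles arise at once from the open-chain dienyne A1. In A1 a (Z)-2-silyloxydiene (C8a=C8–C7=C6) and a ynoate (C4a≡C5) are linked by the C1–C4 chain, with a dithiane at C1 and the silylated C3 carbinol. Heating would give the bicyclic cyclohexadiene A2 by intramolecular Diels–Alder reaction.
- Merits: the stereocentre is purchased and carried, the contiguous C4a/C5/C6 pattern comes from ring formation and not from coupling at a hindered carbon, and no catalyst is needed.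
- Weak points: A1 is a long, sensitive chain whose (Z)-silyl enol ether sits next to a quaternary dithiane carbon. A2 is two hydrogens short of the arene. Its C5 ester must still be grown into the pyranone by chain extension at a doubly ortho-substituted benzoate. Dithiane removal needs oxidants or soft metal salts beside the pyranone.
- Comparison: in stereochemical security this road is better, since nothing rests on an untested induction. The chosen plan sets against it a purchased benzene ring, an intact pyranone unit, routine steps up to the precursor, and a known racemic ring closure with resolution in reserve.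

**Alternative 2:** The cut is at C4–C4a and C1–C8a. Aryl iodide A3 and the chiral iodoalkene A4 would be joined under palladium catalysis with a bicyclic alkene mediator (Catellani reaction). Ortho C–H alkylation makes C4–C4a; after extrusion of the mediator a 6-exo Heck cyclisation makes C1–C8a, giving A5 with an exocyclic methylene at C1.
- Merits: one step from two simple partners to the bicyclic core, and the configuration comes from the chiral pool.
- Weak points: the iodide carbon of A4 is next to a branched silyloxy carbon, which slows its addition to the palladacycle and opens β-elimination paths. A5 has hydrogen at C5, so the pyranone must still be brought in by halogenation para to the methoxy group and a coupling as hindered as the one in the chosen route. The methylene must be cleaved oxidatively before the electron-rich pyranone is present. The C8 methyl ether must be removed with a boron halide beside a β-oxygenated ketone, which invites aromatisation.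
- Comparison: this road reaches the ring system faster and is safer in configuration. The chosen plan sets against it a ketone formed directly at the right oxidation level, every aryl substituent in place before the aldol unit exists, and a neutral endgame.

**Alternative 3:** The ring is made first and only the C3–O bond is cut. The ketal-locked dihydronaphthalene A6 (C3=C4 alkene) would be epoxidised with a chiral (salen)MnCl catalyst and a stoichiometric oxidant to cis-epoxide A7. Hydrogenolysis would then open the benzylic C4–O bond and remove the benzyl ethers, and the ketal would be hydrolysed.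
- Merits: a cis-disubstituted, arene-conjugated alkene is the best substrate class for this epoxidation, so the enantioselective step is better precedented than the hydroacylation. One hydrogenolysis does three jobs.
- Weak points: A6 is the ketal of the keto tautomer of a 1-naphthol. It needs a separate tetralone synthesis, ketalisation and introduction of the C3=C4 bond out of conjugation, and it re-aromatises with traces of acid. The oxidant can attack the nucleophilic C3 of the pyranone. The final ketal hydrolysis brings acid to the β-hydroxy ketone.
- Comparison: the asymmetric step is more reliable here. The chosen plan sets against it ring closure and stereocentre in one redox-neutral step, no oxidant near the pyranone, and no acid after the aldol unit is formed.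

Key step: step 13

Assumption: the sense of induction of a rhodium bisphosphine catalyst on an enol ester cannot be predicted from alkyl-substituted alkenes, so the ligand antipode used in step 13 is whichever one delivers 3S.

## Route

Step 1
Reactants: 1 methyl orsellinate (methyl 2,4-dihydroxy-6-methylbenzoate)
Product: 2 methyl 2-hydroxy-6-methyl-4-{[(trifluoromethyl)sulfonyl]oxy}benzoate
Conditions: Tf2O, pyridine, CH2Cl2, −10 °C
Reagents that add atoms: trifluoromethanesulfonic anhydride, O=S(=O)(OS(=O)(=O)C(F)(F)F)C(F)(F)F
Why: Phenol sulfonylation; the C2 hydroxyl is hydrogen-bonded to the ester carbonyl and flanked by it, so the free C4 hydroxyl should be triflated selectively.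

Step 2
Reactants: 2 methyl 2-hydroxy-6-methyl-4-{[(trifluoromethyl)sulfonyl]oxy}benzoate; 3 phenylboronic acid
Product: 4 methyl 2-hydroxy-6-methyl-4-phenylbenzoate
Conditions: Pd(PPh3)4 (cat.), K3PO4, 1,4-dioxane/H2O, 85 °C
Reagents that add atoms: none
Why: Suzuki–Miyaura coupling of an unhindered aryl triflate; the hydrogen-bonded ortho-hydroxy ester is a spectator under phosphate base.

Step 3
Reactants: 4 methyl 2-hydroxy-6-methyl-4-phenylbenzoate
Product: 6 methyl 6-acetoxy-3-bromo-2-methyl-4-phenylbenzoate, via bromophenol ester 5 (not isolated)
Conditions: NBS, MeCN, 0 °C; then Ac2O, pyridine, DMAP (cat.), rt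
Reagents that add atoms: N-bromosuccinimide, O=C1CCC(=O)N1Br; acetic anhydride, CC(=O)OC(C)=O
Why: Electrophilic bromination of a phenol goes para to the hydroxyl, here the ring carbon between methyl and phenyl (later C5), as in salicylates and 3,5-disubstituted phenols. Acetylation in the same flask masks the phenol for the radical step that follows.

Step 4
Reactants: 6 methyl 6-acetoxy-3-bromo-2-methyl-4-phenylbenzoate
Product: 7 methyl 6-acetoxy-3-bromo-2-(bromomethyl)-4-phenylbenzoate
Conditions: NBS, AIBN (cat.), PhCF3, 85 °C
Reagents that add atoms: N-bromosuccinimide, O=C1CCC(=O)N1Br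
Why: Wohl–Ziegler bromination; the aryl methyl holds the only benzylic C–H bonds of 6, and acetate, ester and bromine deactivate the ring toward ionic bromination.

Step 5
Reactants: 7 methyl 6-acetoxy-3-bromo-2-(bromomethyl)-4-phenylbenzoate; 8 trimethylsilylacetylene
Product: 9 methyl 6-acetoxy-3-bromo-4-phenyl-2-[3-(trimethylsilyl)prop-2-yn-1-yl]benzoate
Conditions: CuI (cat.), Cs2CO3, n-Bu4NI, MeCN, 40 °C
Reagents that add atoms: none
Why: Copper acetylide substitution of a benzylic bromide (sp3–sp coupling); monovalent copper should not insert into the hindered aryl bromide at this temperature, and the silyl cap prevents double alkylation and slows propargyl–allenyl isomerisation.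

Step 6
Reactants: 9 methyl 6-acetoxy-3-bromo-4-phenyl-2-[3-(trimethylsilyl)prop-2-yn-1-yl]benzoate
Product: 10 4-bromo-2-(hydroxymethyl)-5-phenyl-3-[3-(trimethylsilyl)prop-2-yn-1-yl]phenol
Conditions: i-Bu2AlH (excess), CH2Cl2, −78 → 0 °C; aq. potassium sodium tartrate
Reagents that add atoms: none
Why: Hydride reduction of the methyl ester to the benzylic alcohol with concurrent reductive cleavage of the aryl acetate; aryl bromide and silylalkyne are inert at this temperature. The reduction precedes introduction of the pyranone, whose lactone would not survive it.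

Step 7
Reactants: 10 4-bromo-2-(hydroxymethyl)-5-phenyl-3-[3-(trimethylsilyl)prop-2-yn-1-yl]phenol
Product: 11 3-bromo-6-hydroxy-4-phenyl-2-[3-(trimethylsilyl)prop-2-yn-1-yl]benzaldehyde
Conditions: MnO2 (excess), CH2Cl2, rt
Reagents that add atoms: none
Why: MnO2 oxidises benzylic alcohols selectively and leaves phenol, alkyne and aryl bromide alone; the product is a hydrogen-bonded salicylaldehyde that resists over-oxidation.

Step 8
Reactants: 12 malonyl dichloride (two molecules)
Product: 14 6-chloro-4-hydroxy-2H-pyran-2-one, via pyranone acid chloride 13 (not isolated)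
Conditions: neat, 40 °C; then H2O, 1,4-dioxane, 70 °C
Reagents that add atoms: none
Why: Self-condensation of malonyl dichloride (C-acylation of one molecule by the other, then enol O-acylation) gives the 3-chlorocarbonyl pyranone. Hydrolysis of the acid chloride gives a vinylogous β-keto acid that loses CO2 on warming.

Step 9
Reactants: 14 6-chloro-4-hydroxy-2H-pyran-2-one
Product: 15 4-(benzyloxy)-6-chloro-2H-pyran-2-one
Conditions: BnOH, PPh3, DIAD, THF, 0 °C → rt
Reagents that add atoms: benzyl alcohol, OCc1ccccc1
Why: Mitsunobu etherification; the 4-hydroxy-2-pyranone is an acidic pronucleophile that is alkylated on O4 under these neutral conditions, which spare the C6–Cl bond.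

Step 10
Reactants: 11 3-bromo-6-hydroxy-4-phenyl-2-[3-(trimethylsilyl)prop-2-yn-1-yl]benzaldehyde; 15 4-(benzyloxy)-6-chloro-2H-pyran-2-one
Product: 17 3-[4-(benzyloxy)-2-oxo-2H-pyran-6-yl]-6-hydroxy-4-phenyl-2-[3-(trimethylsilyl)prop-2-yn-1-yl]benzaldehyde, via aryl pinacolboronate 16 (not isolated)
Conditions: B2pin2, Pd2(dba)3 (cat.), XPhos (cat.), KOAc, 1,4-dioxane, 90 °C; then 15, aq. K3PO4, 70 °C
Reagents that add atoms: bis(pinacolato)diboron, CC1(C)OB(OC1(C)C)B1OC(C)(C)C(C)(C)O1 (its boron and pinacol are carried by 16 only)
Why: One-pot Miyaura borylation and Suzuki–Miyaura coupling with a bulky biarylphosphine suited to doubly ortho-substituted partners; the C6–Cl bond of 15 is a vinylogous acyl chloride and should add readily to zerovalent palladium. Aldehyde, phenol and silylalkyne tolerate acetate and phosphate bases.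

Step 11
Reactants: 17 3-[4-(benzyloxy)-2-oxo-2H-pyran-6-yl]-6-hydroxy-4-phenyl-2-[3-(trimethylsilyl)prop-2-yn-1-yl]benzaldehyde
Product: 18 3-[4-(benzyloxy)-2-oxo-2H-pyran-6-yl]-6-hydroxy-4-phenyl-2-(prop-2-yn-1-yl)benzaldehyde
Conditions: AgNO3 (cat.), MeOH/H2O/CH2Cl2, rt
Reagents that add atoms: none
Why: Silver-catalysed protodesilylation of an alkynylsilane through the silver acetylide; it is neutral, so neither the pyranone ether nor the doubly activated C4 methylene (prone to base-induced allene formation) is put at risk.

Step 12
Reactants: 18 3-[4-(benzyloxy)-2-oxo-2H-pyran-6-yl]-6-hydroxy-4-phenyl-2-(prop-2-yn-1-yl)benzaldehyde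
Product: 19 3-[6-(4-benzyloxy-2-oxo-2H-pyran-6-yl)-2-formyl-3-hydroxy-5-phenylphenyl]prop-1-en-2-yl acetate
Conditions: AcOH, [RuCl2(p-cymene)]2 (cat.), P(2-furyl)3 (cat.), Na2CO3 (cat.), toluene, 55 °C
Reagents that add atoms: acetic acid, CC(=O)O
Why: Ruthenium-catalysed Markovnikov addition of a carboxylic acid to a terminal alkyne gives the geminal enol ester. It fixes the double bond at C2=C3, which enolisation of the corresponding methyl ketone could not do.

Step 13
Reactants: 19 3-[6-(4-benzyloxy-2-oxo-2H-pyran-6-yl)-2-formyl-3-hydroxy-5-phenylphenyl]prop-1-en-2-yl acetate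
Product: 20 (3S)-5-[4-(benzyloxy)-2-oxo-2H-pyran-6-yl]-8-hydroxy-1-oxo-6-phenyl-1,2,3,4-tetrahydronaphthalen-3-yl acetate (tetralone numbering)
Conditions: [Rh(cod)Cl]2 (cat.), DTBM-SEGPHOS (cat., antipode chosen for the 3S configuration), NaB[3,5-(CF3)2C6H3]4 (cat.), 1,4-dioxane, 60 °C, no base
Reagents that add atoms: none
Why: Proposed new method: a cationic monovalent rhodium bisphosphine complex should add oxidatively into the formyl C1–H bond of 19, insert the 1,1-disubstituted enol acetate into Rh–H with hydrogen going to C3 and rhodium to the terminus C2, and form C1–C2 by reductive elimination from the seven-membered acyl(alkyl) rhodacycle; the closest known reaction type is the rhodium bisphosphine-catalysed enantioselective endo hydroacylation of 2-(2-substituted allyl)benzaldehydes to 3-substituted 1-tetralones and of 4-substituted pent-4-enals to cyclopentanones, which has not been run on an enol ester. The cyclohexanone ring closes in a formal 6-endo-trig mode between the aldehyde carbon and the alkene terminus. C3 becomes stereogenic when hydrogen is delivered to it, so its configuration is set by the chiral ligand choosing the enantiotopic alkene face, with no other stereocentre in 19 to interfere; the acetate carbonyl can act as a second binding point, as it does in rhodium-catalysed hydrogenation of enol acetates. The step needs six-ring over five-ring closure: the reverse insertion puts rhodium on the tertiary carbon C3, where C1–C3 elimination would have to build a quaternary centre, so that branch should revert by β-hydride elimination. It also needs hydroacylation to outrun decarbonylation, migration of the double bond into conjugation with the arene and loss of acetic acid from the product. The O8–H···O=C1 hydrogen bond holds the formyl group in the ring plane with its C–H bond turned toward the tether, so rhodium arrives on the alkene side; base is left out because a rhodium phenoxide chelate would hold the metal on the far side of C1. The moderate temperature and the poor leaving-group ability of acetate should keep the β-acetoxy ketone intact.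

Step 14
Reactants: 20 (3S)-5-[4-(benzyloxy)-2-oxo-2H-pyran-6-yl]-8-hydroxy-1-oxo-6-phenyl-1,2,3,4-tetrahydronaphthalen-3-yl acetate
Product: 21 (3S)-5-[4-(benzyloxy)-2-oxo-2H-pyran-6-yl]-3,8-dihydroxy-6-phenyl-3,4-dihydronaphthalen-1(2H)-one
Conditions: immobilised Candida antarctica lipase B, n-BuOH, t-BuOMe, 35 °C
Reagents that add atoms: none
Why: Lipase-catalysed alcoholysis of a secondary acetate in organic solvent; no base is present, so the β-acyloxy ketone cannot eliminate. C3 is untouched because only the acyl–oxygen bond breaks.

Step 15
Reactants: 21 (3S)-5-[4-(benzyloxy)-2-oxo-2H-pyran-6-yl]-3,8-dihydroxy-6-phenyl-3,4-dihydronaphthalen-1(2H)-one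
Product: 22 wailupemycin F, (3S)-3,8-dihydroxy-5-(4-hydroxy-2-oxo-2H-pyran-6-yl)-6-phenyl-3,4-dihydronaphthalen-1(2H)-one
Conditions: H2 (1 atm), Pd/C (cat.), EtOAc, rt
Reagents that add atoms: none
Why: Hydrogenolysis of a benzyl ether on a vinylogous ester oxygen is fast; the hydrogen-bonded aryl ketone and the pyranone ring should survive at 1 atm, and the neutral medium spares the aldol unit and C3.

## Compound list

1 | methyl orsellinate (methyl 2,4-dihydroxy-6-methylbenzoate) | COC(=O)c1c(C)cc(O)cc1O | starting material
2 | methyl 2-hydroxy-6-methyl-4-{[(trifluoromethyl)sulfonyl]oxy}benzoate | COC(=O)c1c(C)cc(OS(=O)(=O)C(F)(F)F)cc1O | intermediate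
3 | phenylboronic acid | OB(O)c1ccccc1 | starting material
4 | methyl 2-hydroxy-6-methyl-4-phenylbenzoate | COC(=O)c1c(C)cc(-c2ccccc2)cc1O | intermediate
5 | methyl 3-bromo-6-hydroxy-2-methyl-4-phenylbenzoate | COC(=O)c1c(C)c(Br)c(-c2ccccc2)cc1O | intermediate
6 | methyl 6-acetoxy-3-bromo-2-methyl-4-phenylbenzoate | COC(=O)c1c(C)c(Br)c(-c2ccccc2)cc1OC(C)=O | intermediate
7 | methyl 6-acetoxy-3-bromo-2-(bromomethyl)-4-phenylbenzoate | COC(=O)c1c(CBr)c(Br)c(-c2ccccc2)cc1OC(C)=O | intermediate
8 | trimethylsilylacetylene | C#C[Si](C)(C)C | starting material
9 | methyl 6-acetoxy-3-bromo-4-phenyl-2-[3-(trimethylsilyl)prop-2-yn-1-yl]benzoate | COC(=O)c1c(CC#C[Si](C)(C)C)c(Br)c(-c2ccccc2)cc1OC(C)=O | intermediate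
10 | 4-bromo-2-(hydroxymethyl)-5-phenyl-3-[3-(trimethylsilyl)prop-2-yn-1-yl]phenol | OCc1c(CC#C[Si](C)(C)C)c(Br)c(-c2ccccc2)cc1O | intermediate
11 | 3-bromo-6-hydroxy-4-phenyl-2-[3-(trimethylsilyl)prop-2-yn-1-yl]benzaldehyde | O=Cc1c(CC#C[Si](C)(C)C)c(Br)c(-c2ccccc2)cc1O | intermediate
12 | malonyl dichloride (propanedioyl dichloride) | O=C(Cl)CC(=O)Cl | starting material
13 | 6-chloro-4-hydroxy-2-oxo-2H-pyran-3-carbonyl chloride | O=C(Cl)c1c(O)cc(Cl)oc1=O | intermediate
14 | 6-chloro-4-hydroxy-2H-pyran-2-one | O=c1cc(O)cc(Cl)o1 | intermediate
15 | 4-(benzyloxy)-6-chloro-2H-pyran-2-one | O=c1cc(OCc2ccccc2)cc(Cl)o1 | intermediate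
16 | 6-hydroxy-4-phenyl-3-(4,4,5,5-tetramethyl-1,3,2-dioxaborolan-2-yl)-2-[3-(trimethylsilyl)prop-2-yn-1-yl]benzaldehyde | O=Cc1c(CC#C[Si](C)(C)C)c(B2OC(C)(C)C(C)(C)O2)c(-c2ccccc2)cc1O | intermediate
17 | 3-[4-(benzyloxy)-2-oxo-2H-pyran-6-yl]-6-hydroxy-4-phenyl-2-[3-(trimethylsilyl)prop-2-yn-1-yl]benzaldehyde | O=Cc1c(CC#C[Si](C)(C)C)c(-c2cc(OCc3ccccc3)cc(=O)o2)c(-c2ccccc2)cc1O | intermediate
18 | 3-[4-(benzyloxy)-2-oxo-2H-pyran-6-yl]-6-hydroxy-4-phenyl-2-(prop-2-yn-1-yl)benzaldehyde | O=Cc1c(CC#C)c(-c2cc(OCc3ccccc3)cc(=O)o2)c(-c2ccccc2)cc1O | intermediate
19 | 3-[6-(4-benzyloxy-2-oxo-2H-pyran-6-yl)-2-formyl-3-hydroxy-5-phenylphenyl]prop-1-en-2-yl acetate | O=Cc1c(O)cc(-c2ccccc2)c(-c2cc(OCc3ccccc3)cc(=O)o2)c1CC(=C)OC(C)=O | intermediate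
20 | (3S)-5-[4-(benzyloxy)-2-oxo-2H-pyran-6-yl]-8-hydroxy-1-oxo-6-phenyl-1,2,3,4-tetrahydronaphthalen-3-yl acetate (tetralone numbering) | O=C1C[C@@H](OC(C)=O)Cc2c1c(O)cc(-c1ccccc1)c2-c1cc(OCc2ccccc2)cc(=O)o1 | intermediate
21 | (3S)-5-[4-(benzyloxy)-2-oxo-2H-pyran-6-yl]-3,8-dihydroxy-6-phenyl-3,4-dihydronaphthalen-1(2H)-one | O=C1C[C@@H](O)Cc2c1c(O)cc(-c1ccccc1)c2-c1cc(OCc2ccccc2)cc(=O)o1 | intermediate
22 | wailupemycin F, (3S)-3,8-dihydroxy-5-(4-hydroxy-2-oxo-2H-pyran-6-yl)-6-phenyl-3,4-dihydronaphthalen-1(2H)-one | O=C1C[C@@H](O)Cc2c1c(O)cc(-c1ccccc1)c2-c1cc(O)cc(=O)o1 | target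

## Step count and least certain steps

Total: 15 steps. Longest linear sequence: 13 steps (steps 1–7 and 10–15); steps 8 and 9 make the pyranone fragment.

**Step 13 (key step, proposed new method).**
- What may go wrong: decarbonylation of the acyl rhodium hydride; walking of the double bond into conjugation with the arene through the tertiary, acetate-chelated alkyl rhodium; poor facial selectivity, because the ligand has not been asked to read an acetoxy substituent before; elimination of acetic acid from the product with aromatisation.
- Fallback (known chemistry): from 19, a thiol-catalysed radical-chain hydroacylation (tert-dodecanethiol and di-tert-butyl hyponitrite, both catalytic, 1,4-dioxane, 60 °C). The aroyl radical should add 6-endo to the unsubstituted alkene terminus and the tertiary α-acetoxy radical should take hydrogen from the thiol, as in the known intermolecular additions of aldehydes to enol esters. This would give the racemic acetate F1. Lipase-mediated alcoholysis as in step 14, with an enzyme selected for the (S)-acetate, would resolve F1, leave the (3R)-acetate F2 behind and rejoin the route at 21.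

**Step 10.**
- What may go wrong: slow borylation at the doubly flanked carbon with competing protodebromination; protodeboronation of the hindered, electron-rich boronate; hydrolysis of the chloropyranone; partial loss of the silyl cap in aqueous base.
- Fallback: the pyranone is built on the ring instead of coupled, setting out from 11 and returning at 17.
  - Stille coupling with tributyl(1-ethoxyvinyl)stannane (PdCl2(PPh3)2, toluene, 100 °C) would give the enol ether F3.
  - Aqueous HCl would hydrolyse it to the methyl ketone F4.
  - Me3SiOTf/Et3N would give the bis(trimethylsilyl) derivative F5 (silyl enol ether and silylated phenol).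
  - Condensation with malonyl dichloride 12 (Et2O, −78 °C → rt) and aqueous work-up would give the hydroxypyranone F6.
  - Mitsunobu benzylation of its more acidic pyranone hydroxyl (BnOH, PPh3, DIAD) would give 17.

**Step 12.**
- What may go wrong: attack of the formyl oxygen on the metal-activated alkyne (cyclisation instead of acetate addition); anti-Markovnikov addition; isomerisation of the propargyl arene to an allene.
- Fallback: the aldehyde is masked during the addition, setting out from 18 and returning at 19. HC(OMe)3 with catalytic pyridinium p-toluenesulfonate in MeOH would give the dimethyl acetal F7. The same ruthenium-catalysed addition of acetic acid would give the acetal enol acetate F8. Catalytic pyridinium p-toluenesulfonate in wet acetone would release 19.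

**Step 14.**
- What may go wrong: the lipase may not accept the (S)-acetate of this bicyclic substrate; prolonged exposure could then allow slow elimination of acetic acid.
- Fallback: a more labile acyl group is used, setting out from 18 and returning at 21. Ruthenium-catalysed addition of levulinic acid to 18 would give the enol levulinate F9. The hydroacylation of step 13 would give the tetralone levulinate F10. Hydrazine acetate (CH2Cl2/MeOH, rt) would remove the levulinoyl group as a dihydropyridazinone under near-neutral conditions and give 21.

## Further compounds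

F1 | step 13 | racemic 5-[4-(benzyloxy)-2-oxo-2H-pyran-6-yl]-8-hydroxy-1-oxo-6-phenyl-1,2,3,4-tetrahydronaphthalen-3-yl acetate | O=C1CC(OC(C)=O)Cc2c1c(O)cc(-c1ccccc1)c2-c1cc(OCc2ccccc2)cc(=O)o1
F2 | step 13 | (3R)-5-[4-(benzyloxy)-2-oxo-2H-pyran-6-yl]-8-hydroxy-1-oxo-6-phenyl-1,2,3,4-tetrahydronaphthalen-3-yl acetate | O=C1C[C@H](OC(C)=O)Cc2c1c(O)cc(-c1ccccc1)c2-c1cc(OCc2ccccc2)cc(=O)o1
F3 | step 10 | 3-(1-ethoxyethenyl)-6-hydroxy-4-phenyl-2-[3-(trimethylsilyl)prop-2-yn-1-yl]benzaldehyde | O=Cc1c(CC#C[Si](C)(C)C)c(C(=C)OCC)c(-c2ccccc2)cc1O
F4 | step 10 | 3-acetyl-6-hydroxy-4-phenyl-2-[3-(trimethylsilyl)prop-2-yn-1-yl]benzaldehyde | O=Cc1c(CC#C[Si](C)(C)C)c(C(C)=O)c(-c2ccccc2)cc1O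
F5 | step 10 | 4-phenyl-6-[(trimethylsilyl)oxy]-3-{1-[(trimethylsilyl)oxy]ethenyl}-2-[3-(trimethylsilyl)prop-2-yn-1-yl]benzaldehyde | O=Cc1c(CC#C[Si](C)(C)C)c(C(=C)O[Si](C)(C)C)c(-c2ccccc2)cc1O[Si](C)(C)C
F6 | step 10 | 6-hydroxy-3-(4-hydroxy-2-oxo-2H-pyran-6-yl)-4-phenyl-2-[3-(trimethylsilyl)prop-2-yn-1-yl]benzaldehyde | O=Cc1c(CC#C[Si](C)(C)C)c(-c2cc(O)cc(=O)o2)c(-c2ccccc2)cc1O
F7 | step 12 | 4-(benzyloxy)-6-[3-(dimethoxymethyl)-4-hydroxy-6-phenyl-2-(prop-2-yn-1-yl)phenyl]-2H-pyran-2-one | COC(OC)c1c(CC#C)c(-c2cc(OCc3ccccc3)cc(=O)o2)c(-c2ccccc2)cc1O
F8 | step 12 | 3-[6-(4-benzyloxy-2-oxo-2H-pyran-6-yl)-2-(dimethoxymethyl)-3-hydroxy-5-phenylphenyl]prop-1-en-2-yl acetate | COC(OC)c1c(O)cc(-c2ccccc2)c(-c2cc(OCc3ccccc3)cc(=O)o2)c1CC(=C)OC(C)=O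
F9 | step 14 | 3-[6-(4-benzyloxy-2-oxo-2H-pyran-6-yl)-2-formyl-3-hydroxy-5-phenylphenyl]prop-1-en-2-yl 4-oxopentanoate | O=Cc1c(O)cc(-c2ccccc2)c(-c2cc(OCc3ccccc3)cc(=O)o2)c1CC(=C)OC(=O)CCC(C)=O
F10 | step 14 | (3S)-5-[4-(benzyloxy)-2-oxo-2H-pyran-6-yl]-8-hydroxy-1-oxo-6-phenyl-1,2,3,4-tetrahydronaphthalen-3-yl 4-oxopentanoate | O=C1C[C@@H](OC(=O)CCC(C)=O)Cc2c1c(O)cc(-c1ccccc1)c2-c1cc(OCc2ccccc2)cc(=O)o1
A1 | alternative 1 | methyl 5-[(tert-butyldimethylsilyl)oxy]-6-{2-[(1Z,3E)-4-phenyl-2-(triethylsilyloxy)buta-1,3-dien-1-yl]-1,3-dithian-2-yl}hex-2-ynoate, carbinol carbon configured as C3 of 22 | COC(=O)C#CC[C@H](O[Si](C)(C)C(C)(C)C)CC1(SCCCS1)/C=C(O[Si](CC)(CC)CC)/C=C/c1ccccc1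
A2 | alternative 1 | bicyclic cycloadduct with C1 dithiane, C3 tert-butyldimethylsilyl ether configured as in 22, C5 methyl ester, C8 triethylsilyl enol ether and sp3 centres at C6 and C8a | COC(=O)C1=C2C[C@H](O[Si](C)(C)C(C)(C)C)CC3(SCCCS3)C2C(O[Si](CC)(CC)CC)=CC1c1ccccc1
A3 | alternative 2 | 4-iodo-3-methoxy-1,1'-biphenyl | COc1cc(-c2ccccc2)ccc1I
A4 | alternative 2 | tert-butyl{[(2R)-1-iodopent-4-en-2-yl]oxy}dimethylsilane | C=CC[C@@H](O[Si](C)(C)C(C)(C)C)CI
A5 | alternative 2 | tert-butyl{[(2R)-5-methoxy-4-methylidene-7-phenyl-1,2,3,4-tetrahydronaphthalen-2-yl]oxy}dimethylsilane | C=C1C[C@@H](O[Si](C)(C)C(C)(C)C)Cc2cc(-c3ccccc3)cc(OC)c12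
A6 | alternative 3 | 1,3-dioxolane ketal of 8-(benzyloxy)-5-[4-(benzyloxy)-2-oxo-2H-pyran-6-yl]-6-phenylnaphthalen-1(2H)-one (C3=C4 alkene) | O1CCOC12CC=Cc3c(-c4cc(OCc5ccccc5)cc(=O)o4)c(-c4ccccc4)cc(OCc4ccccc4)c32
A7 | alternative 3 | cis-3,4-epoxide of A6 with the C3–O bond configured as in 22 | O1CCOC12C[C@H]3O[C@H]3c3c(-c4cc(OCc5ccccc5)cc(=O)o4)c(-c4ccccc4)cc(OCc4ccccc4)c32
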